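## Retrosynthetic overview

- The target is a trans-(3R,4S)-3,4-diarylchroman whose 4-aryl group carries a (3R)-isoflavan unit. The four benzene rings come from the building blocks. The isoflavan pyran ring is made first (chalcone → isoflavone → 2H-chromene → asymmetric hydrogenation).
- The pyran ring of the diarylchroman (O1, C2, C3, C4, C4a, C8a) is closed last by disconnecting C3–C4 and O1–C2. This is an aminocatalytic formal [4+2] between an ortho-quinone methide (O1=C8a–C4a=C4) and the enamine of an arylacetaldehyde (C2–C3). C2 enters as a lactol carbon and is then reduced.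
- Enabling feature: C4 is a diarylmethine with O1 ortho (on C8a) and O7 para to C4a, and its second aryl ring has ortho-OMe and para-O donors. The carbinol precursor therefore ionises to a planar, fourfold donor-stabilised o-quinone methide, so both carbinol epimers converge. C3, being α to the masked aldehyde C2, can equilibrate to the trans arrangement.
- The carbinol comes from the aryllithium of a brominated (3R)-isoflavan and a salicylaldehyde. Hydrogenolysis of four benzyl ethers ends the route.

Key step: step 11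

Remarks on the chemistry:
- The SMILES is read as the trans-(3R,4S)-diarylchroman bearing a (3R)-isoflavan unit.
- The sense of induction of the chiral catalysts in steps 6 and 11 is assigned by analogy with established models. It would be checked on the first run, and the antipodal catalyst used if the sense were reversed.

## Route

Step 1
Reactants: 1 5-bromo-2-hydroxy-4-methoxybenzaldehyde
Product: 2 2-(benzyloxy)-5-bromo-4-methoxybenzaldehyde
Conditions: BnBr, K2CO3, DMF, 60 °C
Reagents that add atoms: benzyl bromide, BrCc1ccccc1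
Why: Williamson O-alkylation of the only phenol, with no competing nucleophilic site.

Step 2
Reactants: 2 2-(benzyloxy)-5-bromo-4-methoxybenzaldehyde; 3 1-[4-(benzyloxy)-2-hydroxyphenyl]ethan-1-one
Product: 4 (E)-1-[4-(benzyloxy)-2-hydroxyphenyl]-3-[2-(benzyloxy)-5-bromo-4-methoxyphenyl]prop-2-en-1-one
Conditions: KOH (50% aq.), EtOH, rt
Reagents that add atoms: none
Why: Claisen–Schmidt condensation of the methyl ketone enolate with a non-enolisable aldehyde, where dehydration should give the conjugated E-enone.

Step 3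
Reactants: 4 the 2'-hydroxychalcone
Product: 5 1-[4-(benzyloxy)-2-hydroxyphenyl]-2-[2-(benzyloxy)-5-bromo-4-methoxyphenyl]-3,3-dimethoxypropan-1-one (racemic)
Conditions: Tl(NO3)3·3H2O (1.1 equiv), MeOH, rt
Reagents that add atoms: methanol, CO
Why: Thallium(III)-mediated oxidative 1,2-aryl migration of a 2'-hydroxychalcone (the classical isoflavone route), in which the electron-rich B-ring shifts from Cβ to Cα and methanol traps Cβ as the dimethyl acetal.

Step 4
Reactants: 5 the β-keto dimethyl acetal
Product: 6 7-(benzyloxy)-3-[2-(benzyloxy)-5-bromo-4-methoxyphenyl]-4H-chromen-4-one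
Conditions: conc. HCl (cat.), MeOH, reflux
Reagents that add atoms: none
Why: Acid-catalysed attack of the 2'-phenol on the acetal carbon and loss of two methanol molecules closes the γ-pyrone ring, and aryl benzyl ethers and the aryl bromide should tolerate brief methanolic HCl.

Step 5
Reactants: 6 the isoflavone
Product: 8 7-(benzyloxy)-3-[2-(benzyloxy)-5-bromo-4-methoxyphenyl]-2H-chromene, via isoflavan-4-ol 7 (not isolated)
Conditions: NaBH4, THF/EtOH, 0 °C → rt; work-up; then p-TsOH·H2O (5 mol%), toluene, 70 °C
Reagents that add atoms: none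
Why: Borohydride reduces the isoflavone by conjugate then carbonyl reduction, and the benzylic 4-hydroxyl (para to the 7-benzyloxy group) then ionises under catalytic acid and loses H-3 (E1 dehydration) to give the aryl-conjugated 2H-chromene.

Step 6
Reactants: 8 the 3-aryl-2H-chromene
Product: 9 (3R)-7-(benzyloxy)-3-[2-(benzyloxy)-5-bromo-4-methoxyphenyl]chroman
Conditions: [Ir(cod)(L*)]BArF (1–2 mol%, L* = chiral phosphinite–oxazoline of the ThrePHOX type, antipode chosen for 3R), H2 (50 bar), CH2Cl2, rt
Reagents that add atoms: none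
Why: Iridium/P,N-catalysed asymmetric hydrogenation of a trisubstituted aryl alkene, a reaction type established on 3-aryl-2H-chromenes, where the ligand controls the face of hydrogen delivery to set C3 as R and the cationic Ir catalyst should leave the aryl bromide and benzyl ethers intact.

Step 7
Reactants: 9 the (3R)-bromo-isoflavan; 10 4-(benzyloxy)-2-hydroxybenzaldehyde
Product: 13 [4-(benzyloxy)-2-hydroxyphenyl]{4-(benzyloxy)-5-[(3R)-7-(benzyloxy)chroman-3-yl]-2-methoxyphenyl}methanol (mixture of carbinol epimers), via aryllithium 11 (not isolated), via sodium phenolate 12 (not isolated)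
Conditions: 9, n-BuLi (1.05 equiv), THF, –78 °C; then 10 pre-treated with NaH (THF, 0 °C), –78 → –20 °C; aq. NH4Cl; chromatography on Et3N-deactivated silica
Reagents that add atoms: none
Why: Bromine–lithium exchange (aryllithium stabilised by the ortho-methoxy group) followed by 1,2-addition to the aldehyde, whose phenol is masked as the phenolate; the new carbinol centre is formed without control, which does not matter because step 11 erases it.

Step 8
Reactants: 14 2-hydroxy-4,5-dimethoxybenzaldehyde
Product: 15 2-(benzyloxy)-4,5-dimethoxybenzaldehyde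
Conditions: BnBr, K2CO3, DMF, 60 °C
Reagents that add atoms: benzyl bromide, BrCc1ccccc1
Why: Williamson O-alkylation of the single phenol.

Step 9
Reactants: 15 2-(benzyloxy)-4,5-dimethoxybenzaldehyde
Product: 16 1-(benzyloxy)-4,5-dimethoxy-2-(2-methoxyethenyl)benzene (E/Z mixture)
Conditions: Ph3P(CH2OMe)Cl, KOtBu, THF, 0 °C → rt
Reagents that add atoms: (methoxymethyl)triphenylphosphonium chloride, COC[P+](c1ccccc1)(c1ccccc1)c1ccccc1.[Cl-]
Why: Wittig one-carbon homologation with the methoxymethylene ylide, where the alkene geometry is irrelevant because both isomers hydrolyse to the same aldehyde.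

Step 10
Reactants: 16 the enol ether
Product: 17 2-[2-(benzyloxy)-4,5-dimethoxyphenyl]acetaldehyde
Conditions: 2 M aq. HCl, THF, 50 °C; used at once
Reagents that add atoms: water, O
Why: Acid hydrolysis of an enol ether (C-protonation, hydration of the oxocarbenium ion, loss of methanol) gives the arylacetaldehyde, which is used fresh to avoid self-aldolisation.

Step 11
Reactants: 13 the o-hydroxybenzhydrol (carbinol epimers); 17 the arylacetaldehyde
Product: 20 (3R,4S)-7-(benzyloxy)-4-{4-(benzyloxy)-5-[(3R)-7-(benzyloxy)chroman-3-yl]-2-methoxyphenyl}-3-[2-(benzyloxy)-4,5-dimethoxyphenyl]chroman-2-ol (both C2 anomers), via ortho-quinone methide 18 (not isolated), via enamine 19 (not isolated)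
Conditions: (R)-α,α-diphenylprolinol trimethylsilyl ether (20 mol%), PhCO2H (20 mol%), CHCl3, 0 °C → rt; 17 (2 equiv) added slowly
Reagents that add atoms: none
Why: The acid co-catalyst ionises the fourfold donor-stabilised carbinol 13 to the planar o-quinone methide 18 (both carbinol epimers converge) while the amine turns 17 into the E-enamine 19; the aryl-bearing enamine carbon adds to the methide carbon (C3–C4), the freed phenol oxygen closes onto the iminium carbon (O1–C2, 6-exo-trig), and hydrolysis of the N,O-aminal by the water released earlier frees the lactol and the catalyst. The closest known reaction type is the diarylprolinol-silyl-ether-catalysed formal [4+2] (Michael addition/hemiacetalisation) of enolisable aldehydes with o-quinone methides generated in situ, which gives trans-3,4-disubstituted chroman-2-ols. C4 is set by the catalyst: the CPh2(OTMS) group blocks one enamine face and the synclinal approach known from enamine Michael additions fixes the methide face, which with the (R)-catalyst should correspond to 4S. C3 is set as 3R in the same bond-forming event and is also under thermodynamic control, because the lactol can open to the α-aryl aldehyde and any 3,4-cis material should epimerise to the trans-diequatorial lactol. The step needs C–C bond formation at the aryl-bearing carbon (secured by enamine polarity), ring closure through one oxygen only (O1 is the only free phenol, all other oxygens being ethers), and catalyst control over the isoflavan centre, which lies four bonds from C4 across an arene and should exert no bias.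

Step 12
Reactants: 20 the chroman-2-ol
Product: 21 (3R,4S)-7-(benzyloxy)-4-{4-(benzyloxy)-5-[(3R)-7-(benzyloxy)chroman-3-yl]-2-methoxyphenyl}-3-[2-(benzyloxy)-4,5-dimethoxyphenyl]chroman
Conditions: Et3SiH (5 equiv), BF3·OEt2 (2 equiv), CH2Cl2, –78 → –30 °C
Reagents that add atoms: none
Why: Ionic hydrogenation of a lactol, in which BF3 ionises the anomeric hydroxyl to the cyclic oxocarbenium ion and the silane reduces it at C2, leaving C3 and C4 untouched as long as the low temperature suppresses loss of H-3.

Step 13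
Reactants: 21 the tetrabenzyl ether
Product: 22 (3R,4S)-4-{4-hydroxy-5-[(3R)-7-hydroxychroman-3-yl]-2-methoxyphenyl}-3-(2-hydroxy-4,5-dimethoxyphenyl)chroman-7-ol (target)
Conditions: H2 (1 atm), 10% Pd/C, EtOAc/MeOH, rt
Reagents that add atoms: none
Why: Hydrogenolysis of the four aryl benzyl ethers, where the methyl ethers, the chroman C–O bonds (C2 is not benzylic) and the C–C-bonded stereocentres should be inert.

## Compound list

1 | 5-bromo-2-hydroxy-4-methoxybenzaldehyde | COc1cc(O)c(C=O)cc1Br | starting material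
2 | 2-(benzyloxy)-5-bromo-4-methoxybenzaldehyde | COc1cc(OCc2ccccc2)c(C=O)cc1Br | intermediate
3 | 1-[4-(benzyloxy)-2-hydroxyphenyl]ethan-1-one | CC(=O)c1ccc(OCc2ccccc2)cc1O | starting material
4 | (E)-1-[4-(benzyloxy)-2-hydroxyphenyl]-3-[2-(benzyloxy)-5-bromo-4-methoxyphenyl]prop-2-en-1-one | COc1cc(OCc2ccccc2)c(/C=C/C(=O)c2ccc(OCc3ccccc3)cc2O)cc1Br | intermediate
5 | 1-[4-(benzyloxy)-2-hydroxyphenyl]-2-[2-(benzyloxy)-5-bromo-4-methoxyphenyl]-3,3-dimethoxypropan-1-one (racemic) | COc1cc(OCc2ccccc2)c(C(C(OC)OC)C(=O)c2ccc(OCc3ccccc3)cc2O)cc1Br | intermediate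
6 | 7-(benzyloxy)-3-[2-(benzyloxy)-5-bromo-4-methoxyphenyl]-4H-chromen-4-one | COc1cc(OCc2ccccc2)c(-c2coc3cc(OCc4ccccc4)ccc3c2=O)cc1Br | intermediate
7 | 7-(benzyloxy)-3-[2-(benzyloxy)-5-bromo-4-methoxyphenyl]chroman-4-ol (racemic, cis/trans; not isolated) | COc1cc(OCc2ccccc2)c(C2COc3cc(OCc4ccccc4)ccc3C2O)cc1Br | intermediate
8 | 7-(benzyloxy)-3-[2-(benzyloxy)-5-bromo-4-methoxyphenyl]-2H-chromene | COc1cc(OCc2ccccc2)c(C2=Cc3ccc(OCc4ccccc4)cc3OC2)cc1Br | intermediate
9 | (3R)-7-(benzyloxy)-3-[2-(benzyloxy)-5-bromo-4-methoxyphenyl]chroman | COc1cc(OCc2ccccc2)c([C@@H]2COc3cc(OCc4ccccc4)ccc3C2)cc1Br | intermediate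
10 | 4-(benzyloxy)-2-hydroxybenzaldehyde | O=Cc1ccc(OCc2ccccc2)cc1O | starting material
11 | {4-(benzyloxy)-5-[(3R)-7-(benzyloxy)chroman-3-yl]-2-methoxyphenyl}lithium (not isolated) | COc1cc(OCc2ccccc2)c([C@@H]2COc3cc(OCc4ccccc4)ccc3C2)cc1[Li] | intermediate
12 | sodium 5-(benzyloxy)-2-formylphenolate (not isolated) | [Na+].[O-]c1cc(OCc2ccccc2)ccc1C=O | intermediate
13 | [4-(benzyloxy)-2-hydroxyphenyl]{4-(benzyloxy)-5-[(3R)-7-(benzyloxy)chroman-3-yl]-2-methoxyphenyl}methanol (both carbinol epimers) | COc1cc(OCc2ccccc2)c([C@@H]2COc3cc(OCc4ccccc4)ccc3C2)cc1C(O)c1ccc(OCc2ccccc2)cc1O | intermediate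
14 | 2-hydroxy-4,5-dimethoxybenzaldehyde | COc1cc(O)c(C=O)cc1OC | starting material
15 | 2-(benzyloxy)-4,5-dimethoxybenzaldehyde | COc1cc(OCc2ccccc2)c(C=O)cc1OC | intermediate
16 | 1-(benzyloxy)-4,5-dimethoxy-2-(2-methoxyethenyl)benzene (E/Z mixture) | COc1cc(OCc2ccccc2)c(C=COC)cc1OC | intermediate
17 | 2-[2-(benzyloxy)-4,5-dimethoxyphenyl]acetaldehyde | COc1cc(OCc2ccccc2)c(CC=O)cc1OC | intermediate
18 | (6E)-3-(benzyloxy)-6-({4-(benzyloxy)-5-[(3R)-7-(benzyloxy)chroman-3-yl]-2-methoxyphenyl}methylidene)cyclohexa-2,4-dien-1-one (o-quinone methide; not isolated) | COc1cc(OCc2ccccc2)c([C@@H]2COc3cc(OCc4ccccc4)ccc3C2)cc1/C=C1\C=CC(OCc2ccccc2)=CC1=O | intermediate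
19 | (E)-enamine of 17 with (R)-2-{diphenyl[(trimethylsilyl)oxy]methyl}pyrrolidine (not isolated) | COc1cc(OCc2ccccc2)c(/C=C/N2CCC[C@@H]2C(O[Si](C)(C)C)(c2ccccc2)c2ccccc2)cc1OC | intermediate
20 | (3R,4S)-7-(benzyloxy)-4-{4-(benzyloxy)-5-[(3R)-7-(benzyloxy)chroman-3-yl]-2-methoxyphenyl}-3-[2-(benzyloxy)-4,5-dimethoxyphenyl]chroman-2-ol (C2 anomers) | COc1cc(OCc5ccccc5)c([C@@H]2C(O)Oc3cc(OCc6ccccc6)ccc3[C@H]2c2cc([C@@H]3COc4cc(OCc7ccccc7)ccc4C3)c(OCc8ccccc8)cc2OC)cc1OC | intermediate
21 | (3R,4S)-7-(benzyloxy)-4-{4-(benzyloxy)-5-[(3R)-7-(benzyloxy)chroman-3-yl]-2-methoxyphenyl}-3-[2-(benzyloxy)-4,5-dimethoxyphenyl]chroman | COc1cc(OCc5ccccc5)c([C@@H]2COc3cc(OCc6ccccc6)ccc3[C@H]2c2cc([C@@H]3COc4cc(OCc7ccccc7)ccc4C3)c(OCc8ccccc8)cc2OC)cc1OC | intermediate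
22 | (3R,4S)-4-{4-hydroxy-5-[(3R)-7-hydroxychroman-3-yl]-2-methoxyphenyl}-3-(2-hydroxy-4,5-dimethoxyphenyl)chroman-7-ol | COc1cc(O)c([C@@H]2COc3cc(O)ccc3[C@H]2c2cc([C@@H]3COc4cc(O)ccc4C3)c(O)cc2OC)cc1OC | target

## Step count and risks

Total step count: 13.
Longest linear sequence: 10 steps (steps 1–7, then 11–13).

Steps most likely to fail:

1. Step 11 (key step). The strongly donor-stabilised o-quinone methide may react slowly or reversibly with the enamine, so catalyst control at C4 could be lost through retro-addition, and self-condensation of the arylacetaldehyde may outrun the cross-reaction. The fallback sets out from carbinol 13 and the E isomer of enol ether 16 (separated from the Z isomer by chromatography). A chiral BINOL-derived phosphoric acid (TRIP type, 5–10 mol%, CH2Cl2, –20 °C) would generate the o-quinone methide as a hydrogen-bonded ion pair, and an inverse-electron-demand oxa-Diels–Alder reaction with the enol ether would close the same ring. Endo addition of the E alkene should give (2S,3R,4S)-7-(benzyloxy)-4-{4-(benzyloxy)-5-[(3R)-7-(benzyloxy)chroman-3-yl]-2-methoxyphenyl}-3-[2-(benzyloxy)-4,5-dimethoxyphenyl]-2-methoxychroman F1, with the 3,4-trans relationship following from the alkene geometry. Reduction of the acetal with Et3SiH/BF3·OEt2 (as in step 12) returns to the route at 21.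

2. Step 6. The ortho-benzyloxy group twists the aryl ring and crowds the trisubstituted alkene, so the hydrogenation may stall or give poor facial selectivity. The fallback sets out from isoflavone 6. Asymmetric transfer hydrogenation with a Ru(II)–arene–TsDPEN catalyst (HCO2H/Et3N, EtOAc, 40 °C; enantiomer chosen for 3R) should effect conjugate reduction and then carbonyl reduction of the isoflavanone under dynamic kinetic resolution. This would give (3R,4R)-7-(benzyloxy)-3-[2-(benzyloxy)-5-bromo-4-methoxyphenyl]chroman-4-ol F2. Ionic deoxygenation of the benzylic hydroxyl (Et3SiH in excess, TFA, CH2Cl2, –40 °C, kept cold to suppress elimination to the chromene) returns to the route at 9.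

3. Step 12. The oxocarbenium ion may lose H-3 to a 4H-chromene, whose re-protonation would erode the trans relationship, and the Lewis acid may trigger cleavage at the doubly benzylic C4. The fallback sets out from lactol 20. NaBH4 (THF/MeOH, 0 °C) reduces the ring-opened hydroxy aldehyde to (2R,3S)-3-[4-(benzyloxy)-2-hydroxyphenyl]-3-{4-(benzyloxy)-5-[(3R)-7-(benzyloxy)chroman-3-yl]-2-methoxyphenyl}-2-[2-(benzyloxy)-4,5-dimethoxyphenyl]propan-1-ol F3. Mitsunobu etherification (PPh3, DIAD, THF, 0 °C) then recloses the O1–C2 bond (6-exo-tet) without touching either stereocentre and returns to the route at 21.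

Further compounds
F1 | step 11 | (2S,3R,4S)-7-(benzyloxy)-4-{4-(benzyloxy)-5-[(3R)-7-(benzyloxy)chroman-3-yl]-2-methoxyphenyl}-3-[2-(benzyloxy)-4,5-dimethoxyphenyl]-2-methoxychroman | COc1cc(OCc5ccccc5)c([C@@H]2[C@@H](OC)Oc3cc(OCc6ccccc6)ccc3[C@H]2c2cc([C@@H]3COc4cc(OCc7ccccc7)ccc4C3)c(OCc8ccccc8)cc2OC)cc1OC
F2 | step 6 | (3R,4R)-7-(benzyloxy)-3-[2-(benzyloxy)-5-bromo-4-methoxyphenyl]chroman-4-ol | COc1cc(OCc2ccccc2)c([C@@H]2COc3cc(OCc4ccccc4)ccc3[C@@H]2O)cc1Br
F3 | step 12 | (2R,3S)-3-[4-(benzyloxy)-2-hydroxyphenyl]-3-{4-(benzyloxy)-5-[(3R)-7-(benzyloxy)chroman-3-yl]-2-methoxyphenyl}-2-[2-(benzyloxy)-4,5-dimethoxyphenyl]propan-1-ol | COc1cc(OCc5ccccc5)c([C@H](CO)[C@@H](c3ccc(OCc6ccccc6)cc3O)c2cc([C@@H]3COc4cc(OCc7ccccc7)ccc4C3)c(OCc8ccccc8)cc2OC)cc1OC
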